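**Retrosynthetic overview**
1. The target's six phenols are carried as benzyl ethers and freed last from 12 by hydrogenolysis.
2. Key disconnection: the C4–C8 interflavan bond and the O1–C2 bond of the upper ring C are cut together, giving the open-chain epoxy alcohol 7 and tetra-O-benzyl-epicatechin 9 (one step from bought (−)-epicatechin).
3. Enabling feature: in the upper unit C2 is benzylic to ring B and para to O4', and C4 is benzylic to ring A, para to O7 and ortho to O1, so both carbons flanking the carbinol C3 ionise easily; C8 of ring A of epicatechin, between O7 and O1, is the accessible nucleophilic carbon.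
4. 7 comes from chalcone 4 by catalytic asymmetric epoxidation (sets C3 and the epoxide carbon that becomes C2), ketone reduction and deallylation; 4 comes from an acetophenone and an aldehyde by aldol condensation.
5. Ring order: rings A and B of the upper unit and all three rings of the lower unit are bought; the upper ring C is the only ring made, in step 7, in the same operation as the interflavan bond.

Key step: step 7

Remark: the carbinol carbon of 6 and 7 (later C4) forms as a mixture of epimers and is drawn without configuration, because this centre is ionised in step 7; any minor enantiomer carried from step 3 becomes a diastereomer of 12 after coupling with enantiopure 9 and should be separable there.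

**Step 1**
Reactants: 1 1-[4-(benzyloxy)-2-hydroxyphenyl]ethan-1-one
Product: 2 1-[4-(benzyloxy)-2-(prop-2-en-1-yloxy)phenyl]ethan-1-one
Conditions: allyl bromide (1.5 equiv), K2CO3, DMF, 60 °C
Reagents that add atoms: allyl bromide C=CCBr
Why: Williamson etherification of the hydrogen-bonded 2-hydroxyl masks the phenol against the basic peroxide of step 3 with a group that can later be removed under neutral conditions; no stereocentre is formed.

**Step 2**
Reactants: 2 1-[4-(benzyloxy)-2-(prop-2-en-1-yloxy)phenyl]ethan-1-one; 3 4-(benzyloxy)benzaldehyde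
Product: 4 (E)-3-[4-(benzyloxy)phenyl]-1-[4-(benzyloxy)-2-(prop-2-en-1-yloxy)phenyl]prop-2-en-1-one
Conditions: KOH, EtOH, rt
Reagents that add atoms: none
Why: Claisen–Schmidt aldol condensation of the methyl ketone enolate with the non-enolisable aldehyde, followed by dehydration, should give the thermodynamically favoured E-enone; no stereocentre is formed.

**Step 3**
Reactants: 4 (E)-chalcone
Product: 5 [4-(benzyloxy)-2-(prop-2-en-1-yloxy)phenyl][(2S,3R)-3-[4-(benzyloxy)phenyl]oxiran-2-yl]methanone
Conditions: poly-D-leucine, urea–H2O2, DBU, THF, rt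
Reagents that add atoms: urea–hydrogen peroxide OO.NC(N)=O
Why: Juliá–Colonna epoxidation (Weitz–Scheffer conjugate addition of hydroperoxide inside the helical polypeptide) should set both epoxide carbons as the trans-(2S,3R) oxirane, poly-D-leucine being chosen because the L-polymer is known to give the (2R,3S) series with chalcones; the allyl ether alkene is not electrophilic and should stay untouched.

**Step 4**
Reactants: 5 trans-(2S,3R)-epoxy ketone
Product: 6 [4-(benzyloxy)-2-(prop-2-en-1-yloxy)phenyl][(2R,3R)-3-[4-(benzyloxy)phenyl]oxiran-2-yl]methanol (both carbinol epimers)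
Conditions: NaBH4, MeOH/THF, 0 °C
Reagents that add atoms: none
Why: Borohydride 1,2-reduction of the aryl ketone should leave the epoxide and the ethers intact; the new carbinol centre forms as an epimer mixture, which is harmless because that carbon is ionised in step 7 (the oxirane descriptors change only through the priority rules).

**Step 5**
Reactants: 6 allyl-protected epoxy alcohol
Product: 7 5-(benzyloxy)-2-{[(2R,3R)-3-[4-(benzyloxy)phenyl]oxiran-2-yl](hydroxy)methyl}phenol (both carbinol epimers)
Conditions: Pd(PPh3)4 (5 mol%), morpholine, THF, rt; filtered through neutral alumina and used at once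
Reagents that add atoms: none
Why: Tsuji–Trost-type deallylation, in which zerovalent palladium ionises the aryl allyl ether to a π-allyl complex that morpholine captures, should free the phenol under near-neutral conditions that spare the benzyl ethers and the acid-labile epoxide; no stereocentre changes.

**Step 6**
Reactants: 8 (−)-epicatechin
Product: 9 5,7,3',4'-tetra-O-benzyl-(−)-epicatechin
Conditions: BnBr (4.2 equiv), K2CO3, DMF, 0 °C to rt, argon
Reagents that add atoms: benzyl bromide BrCc1ccccc1
Why: Williamson etherification of the four phenoxides should leave the secondary 3-hydroxyl free, since K2CO3 does not deprotonate it, and should not touch the two stereocentres at room temperature under argon.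

**Step 7**
Reactants: 7 phenolic epoxy alcohol; 9 5,7,3',4'-tetra-O-benzyl-(−)-epicatechin
Product: 12 hexa-O-benzyl derivative of the target, via flavan-3,4-diol 10 (not isolated), via C4 benzylic cation 11 (not isolated)
Conditions: 9 (3 equiv), Me3SiOTf (0.2 equiv), CH2Cl2, −78 °C to −20 °C; then aq NaHCO3
Reagents that add atoms: none
Why: Proposed new method: the acid should first open the strained epoxide at C2, where the developing cation is stabilised by the para-benzyloxy group of ring B, and the ring-A phenol should close ring C in the 6-endo mode with inversion at C2 to give the 2,3-trans flavan-3,4-diol 10; on warming, the 4-hydroxyl of 10, para to O7 and ortho to O1, should ionise to cation 11, which C8 of 9 captures in a Friedel–Crafts alkylation. The closest known reaction types are the acid-catalysed 6-endo cyclisation of phenol-tethered aryl epoxides to 2,3-trans-flavan-3-ols and the Lewis-acid coupling of C4-oxygenated flavan-3-ols with benzylated flavan-3-ol nucleophiles, merged here in one flask. C2 is controlled by the epoxide configuration (anti opening, both substituents equatorial in the new ring), C4 by attack on the half-chair cation anti to the 3-hydroxyl, and C3 is carried unchanged from step 3, so the one catalytic event relays to the other two centres. The step needs C8 over C6 selectivity in 9, secured because C6 is flanked by two benzyloxy groups whereas C8 lies between the ring oxygen and one benzyloxy group. It also needs ring closure before C4 ionisation, which epoxide strain and intramolecular delivery at −78 °C should secure, and both carbinol epimers of 7 converge on the same cation. Excess 9 and the lower nucleophilicity of the resorcinol-type ring A should suppress self-condensation of 11.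

**Step 8**
Reactants: 12 hexa-O-benzyl derivative of the target
Product: 13 target
Conditions: H2 (1 atm), Pd(OH)2 on carbon, THF/MeOH, rt
Reagents that add atoms: none
Why: Catalytic hydrogenolysis should cleave the six O-benzyl ethers much faster than the cyclic benzylic ether bonds of the two C rings or the interflavan C–C bond, and touches no stereocentre.

**Compound list**
1 | 1-[4-(benzyloxy)-2-hydroxyphenyl]ethan-1-one | CC(=O)c1ccc(OCc2ccccc2)cc1O | starting material
2 | 1-[4-(benzyloxy)-2-(prop-2-en-1-yloxy)phenyl]ethan-1-one | CC(=O)c1ccc(OCc2ccccc2)cc1OCC=C | intermediate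
3 | 4-(benzyloxy)benzaldehyde | O=Cc1ccc(OCc2ccccc2)cc1 | starting material
4 | (E)-3-[4-(benzyloxy)phenyl]-1-[4-(benzyloxy)-2-(prop-2-en-1-yloxy)phenyl]prop-2-en-1-one | O=C(/C=C/c1ccc(OCc2ccccc2)cc1)c1ccc(OCc2ccccc2)cc1OCC=C | intermediate
5 | [4-(benzyloxy)-2-(prop-2-en-1-yloxy)phenyl][(2S,3R)-3-[4-(benzyloxy)phenyl]oxiran-2-yl]methanone (trans-epoxide) | O=C(c1ccc(OCc2ccccc2)cc1OCC=C)[C@H]1O[C@@H]1c1ccc(OCc2ccccc2)cc1 | intermediate
6 | [4-(benzyloxy)-2-(prop-2-en-1-yloxy)phenyl][(2R,3R)-3-[4-(benzyloxy)phenyl]oxiran-2-yl]methanol, both carbinol epimers | OC(c1ccc(OCc2ccccc2)cc1OCC=C)[C@H]1O[C@@H]1c1ccc(OCc2ccccc2)cc1 | intermediate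
7 | 5-(benzyloxy)-2-{[(2R,3R)-3-[4-(benzyloxy)phenyl]oxiran-2-yl](hydroxy)methyl}phenol, both carbinol epimers | OC(c1ccc(OCc2ccccc2)cc1O)[C@H]1O[C@@H]1c1ccc(OCc2ccccc2)cc1 | intermediate
8 | (−)-epicatechin, (2R,3R)-2-(3,4-dihydroxyphenyl)chromane-3,5,7-triol | Oc1cc(O)c2c(c1)O[C@H](c1ccc(O)c(O)c1)[C@H](O)C2 | starting material
9 | 5,7,3',4'-tetra-O-benzyl-(−)-epicatechin, (2R,3R)-5,7-bis(benzyloxy)-2-[3,4-bis(benzyloxy)phenyl]chroman-3-ol | O(Cc1ccccc1)c1cc(OCc2ccccc2)c2c(c1)O[C@H](c1ccc(OCc3ccccc3)c(OCc3ccccc3)c1)[C@H](O)C2 | intermediate
10 | (2S,3R)-7-(benzyloxy)-2-[4-(benzyloxy)phenyl]chromane-3,4-diol, 2,3-trans, both C4 epimers | O(Cc1ccccc1)c1ccc([C@@H]2Oc3cc(OCc4ccccc4)ccc3C(O)[C@H]2O)cc1 | intermediate (not isolated)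
11 | (2S,3R)-7-(benzyloxy)-2-[4-(benzyloxy)phenyl]-3-hydroxychroman-4-ylium, the C4 benzylic cation | O(Cc1ccccc1)c1ccc([C@@H]2Oc3cc(OCc4ccccc4)ccc3[CH+][C@H]2O)cc1 | intermediate (not isolated)
12 | (2R,3R)-5,7-bis(benzyloxy)-8-{(2S,3R,4R)-7-(benzyloxy)-2-[4-(benzyloxy)phenyl]-3-hydroxychroman-4-yl}-2-[3,4-bis(benzyloxy)phenyl]chroman-3-ol | O(Cc1ccccc1)c1ccc([C@@H]2Oc3cc(OCc4ccccc4)ccc3[C@H](c3c(OCc4ccccc4)cc(OCc4ccccc4)c4c3O[C@H](c3ccc(OCc5ccccc5)c(OCc5ccccc5)c3)[C@H](O)C4)[C@H]2O)cc1 | intermediate
13 | (2R,3R)-2-(3,4-dihydroxyphenyl)-8-[(2S,3R,4R)-3,7-dihydroxy-2-(4-hydroxyphenyl)chroman-4-yl]chromane-3,5,7-triol | Oc1ccc([C@@H]2Oc3cc(O)ccc3[C@H](c3c(O)cc(O)c4c3O[C@H](c3ccc(O)c(O)c3)[C@H](O)C4)[C@H]2O)cc1 | target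

**Step count and risks**
Total: 8 steps. Longest linear sequence: 7 steps (steps 1, 2, 3, 4, 5, 7, 8).

Step 7 (the step that goes beyond known chemistry). What may go wrong: ionisation of the C4 carbinol before the epoxide has closed ring C, so that the arene adds to an open-chain cation with poor facial control; capture of the epoxide-derived C2 cation by the arene instead of the phenol; incomplete face selectivity at C4; or attack through C6 of 9. The fallback uses known chemistry, sets out from 7 and comes back at 12. 7 is cyclised alone under weak acid (PPTS, CH2Cl2, 0 °C), the known phenol–epoxide 6-endo closure, and the flavan-3,4-diol 10 is isolated. Acid-catalysed exchange at C4 with 2-ethoxyethanol (CSA, CH2Cl2) then gives the 4-(2-ethoxyethoxy)flavan-3-ol F1, a storable C4 electrophile of the established kind. F1 is coupled with 9 by Me3SiOTf in CH2Cl2 at −78 °C to give 12.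

Step 5. What may go wrong: premature or misdirected attack of the freed phenol on the labile epoxide (5-exo closure at the carbinol-bearing epoxide carbon), or isomerisation of the epoxide on the palladium catalyst or during purification. The fallback sets out from 5 and comes back at 10. The allyl group is removed at the ketone stage (Pd(PPh3)4, morpholine, THF) to give the 2'-hydroxy epoxy ketone F2, in which the phenol is held by a hydrogen bond to the carbonyl group. Mild base (catalytic K2CO3, MeOH, 0 °C) closes F2 in the 6-endo sense with inversion to the trans-(2S,3S)-dihydroflavonol F3, as in the closing stage of the Algar–Flynn–Oyamada reaction. NaBH4 reduces F3 to the flavan-3,4-diol 10, which is then treated with 9 and Me3SiOTf as in the second half of step 7 to reach 12.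

Step 6. What may go wrong: base-induced epimerisation at C2 through opening of ring C to a ring-B quinone methide, C-benzylation of the phloroglucinol ring and air oxidation of the catechol, all of which cut the supply of 9. The fallback sets out from 8 and comes back at 13. Free 8 is used as the nucleophile, as in the classical acid-catalysed condensation of flavan-3,4-diols with free flavan-3-ols. Isolated 10 (made as in the fallback for step 7) and 8 in aqueous THF with dilute HCl should give the 7,4'-di-O-benzyl derivative of the target, F4, to be separated from its C6-linked isomer by chromatography. Hydrogenolysis of F4 over Pd(OH)2 on carbon gives 13 directly.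

**Further compounds**
F1 | step 7 | (2S,3R)-7-(benzyloxy)-2-[4-(benzyloxy)phenyl]-4-(2-ethoxyethoxy)chroman-3-ol, both C4 epimers | O(Cc1ccccc1)c1ccc([C@@H]2Oc3cc(OCc4ccccc4)ccc3C(OCCOCC)[C@H]2O)cc1
F2 | step 5 | [4-(benzyloxy)-2-hydroxyphenyl][(2S,3R)-3-[4-(benzyloxy)phenyl]oxiran-2-yl]methanone | O=C(c1ccc(OCc2ccccc2)cc1O)[C@H]1O[C@@H]1c1ccc(OCc2ccccc2)cc1
F3 | step 5 | (2S,3S)-7-(benzyloxy)-2-[4-(benzyloxy)phenyl]-3-hydroxychroman-4-one | O(Cc1ccccc1)c1ccc([C@@H]2Oc3cc(OCc4ccccc4)ccc3C(=O)[C@H]2O)cc1
F4 | step 6 | (2R,3R)-8-{(2S,3R,4R)-7-(benzyloxy)-2-[4-(benzyloxy)phenyl]-3-hydroxychroman-4-yl}-2-(3,4-dihydroxyphenyl)chromane-3,5,7-triol | O(Cc1ccccc1)c1ccc([C@@H]2Oc3cc(OCc4ccccc4)ccc3[C@H](c3c(O)cc(O)c4c3O[C@H](c3ccc(O)c(O)c3)[C@H](O)C4)[C@H]2O)cc1
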